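**Plan**

- Retrosynthesis: the sulfate S–O bond is cut first, then the O–aryl bond between the ring B oxygen and ring A (SNAr on a 2-fluorobenzaldehyde whose formyl carbon later becomes the sulfated oxygen), and last ring C itself through its C1–C2 and C5–C6 bonds.
- Enabling feature: ring C is a 2,4-dibromophenyl group whose C2–C5 carry Br, H, Br, H, the same sequence as C3–C6 of 3,5-dibromo-2-pyrone. It sits on the ring B oxygen that is crowded between C–Br and C–O, an oxygen that is easy to alkylate but hard to arylate.
- Forward: guaiacol is tribrominated (ring B); its free oxygen is taken through vinyl and bromovinyl ethers to an ethynyl ether; ring C is grown on that oxygen by pyrone Diels-Alder reaction with loss of CO2; demethylation frees the second oxygen, which takes ring A by SNAr; Baeyer-Villiger oxidation and sulfation finish.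
- Stereochemistry: the target has no stereocenter. The only selectivity to be won is regiochemical (2,4- versus 3,5-dibromophenyl), and it comes from the polarisation of the ynol ether and of the pyrone.

Key step: step 7

Remark on the chemistry: the target is drawn as the free aryl hydrogen sulfate, so the route ends with a cold proton exchange of the sulfate salt; coumalic acid, guaiacol and 3,5-dibromo-2-fluorobenzaldehyde are taken as purchasable.

**Route**

Step 1
Reactants: 1 coumalic acid
Product: 2 3,5-dibromo-2H-pyran-2-one
Conditions: NBS (2.5 equiv), LiOAc (cat.), MeCN/H2O 9:1, rt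
Reagents that add atoms: N-bromosuccinimide, O=C1CCC(=O)N1Br
Why: Bromodecarboxylation at C5 (Hunsdiecker-type ipso substitution of the carboxylate) combined with electrophilic bromination at C3 is the standard preparation of this pyrone from coumalic acid.

Step 2
Reactants: 3 guaiacol
Product: 4 2,3,4-tribromo-6-methoxyphenol
Conditions: Br2 (3.2 equiv), AcOH, rt to 50 °C
Reagents that add atoms: bromine, BrBr
Why: Electrophilic aromatic bromination should take the positions para and ortho to the free hydroxyl and para to the methoxy group, leaving only the least activated position (ortho to OMe, meta to OH) unsubstituted.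

Step 3
Reactants: 4 2,3,4-tribromo-6-methoxyphenol
Product: 5 1,2,3-tribromo-4-(2-bromoethoxy)-5-methoxybenzene
Conditions: BrCH2CH2Br (8 equiv), K2CO3, DMF, 70 °C
Reagents that add atoms: 1,2-dibromoethane, BrCCBr
Why: Williamson ether synthesis: the acidic, doubly ortho-substituted phenoxide still displaces a primary bromide by SN2, and the large excess of dibromide suppresses the bis-aryl ether.

Step 4
Reactants: 5 1,2,3-tribromo-4-(2-bromoethoxy)-5-methoxybenzene
Product: 6 1,2,3-tribromo-4-(ethenyloxy)-5-methoxybenzene
Conditions: KOtBu, THF, 0 °C to rt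
Reagents that add atoms: none
Why: E2 dehydrobromination of an aryl 2-bromoethyl ether with a hindered alkoxide is the classical way to aryl vinyl ethers and asks nothing further of the hindered oxygen.

Step 5
Reactants: 6 1,2,3-tribromo-4-(ethenyloxy)-5-methoxybenzene
Product: 8 1,2,3-tribromo-4-{[(Z)-2-bromoethenyl]oxy}-5-methoxybenzene, via dibromide 7 (not isolated)
Conditions: Br2 (1.0 equiv), CH2Cl2, −78 °C; then i-Pr2NEt, −78 °C to rt
Reagents that add atoms: bromine, BrBr
Why: Bromine should add to the enol ether double bond far faster than it attacks the deactivated arene, and the amine then removes HBr from the α-bromo ether (the bromide next to oxygen leaves with oxocarbenium assistance), the established bromination/dehydrobromination route to 2-bromovinyl ethers; the Z isomer is expected to dominate and any E isomer would be carried along.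

Step 6
Reactants: 8 1,2,3-tribromo-4-{[(Z)-2-bromoethenyl]oxy}-5-methoxybenzene
Product: 9 1,2,3-tribromo-4-(ethynyloxy)-5-methoxybenzene
Conditions: KOtBu (2.2 equiv), THF, −78 to 0 °C; cold pH 7 phosphate buffer; used at once as a toluene solution
Reagents that add atoms: none
Why: Anti-periplanar E2 loss of HBr from the (Z)-bromovinyl ether (H on the oxygen-bearing carbon trans to Br) is the classical dehydrohalogenation route to aryloxyacetylenes, and because no organolithium is used the aryl bromides are not exchanged.

Step 7
Reactants: 2 3,5-dibromo-2H-pyran-2-one; 9 1,2,3-tribromo-4-(ethynyloxy)-5-methoxybenzene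
Product: 11 1,2,3-tribromo-4-(2,4-dibromophenoxy)-5-methoxybenzene, via bicyclic lactone 10 (not isolated)
Conditions: toluene, 110 °C, sealed tube, acid-free glassware; 9 added slowly to 2 (2 equiv)
Reagents that add atoms: none
Why: The terminal, nucleophilic CH of ynol ether 9 should attack the electrophilic C6 of pyrone 2 while the oxygen-bearing alkyne carbon bonds to C3, an asynchronous inverse-electron-demand [4+2] cycloaddition that gives bridged lactone 10, which loses CO2 by retro-[4+2] at the reaction temperature and aromatises irreversibly. The closest known reaction type is the Diels-Alder/decarboxylation of 2-pyrones with ynamines and alkynyl ethers to give anilines and aryl ethers, and 3,5-dibromo-2-pyrone is an established ambiphilic diene that takes enol ethers with the same orientation. Ring C closes by an intermolecular [4π+2π] cycloaddition in which both new bonds (C1–C2 and C5–C6 of ring C) form in one six-membered transition state, followed by cycloreversion, so the hindered oxygen never has to attack an aryl electrophile. No stereocenter remains, since the two bridgehead centres of racemic 10 are erased on aromatisation. The step needs regioselectivity (2,4- over 3,5-dibromophenyl), which the matched polarisation of the donor-substituted alkyne and the C6-electrophilic pyrone should secure, and it needs the alkyne to outlast the heating, which an aryl ynol ether can do because it has no alkyl C–H for a retro-ene path to a ketene, while slow addition to excess 2 holds its self-oligomerisation down.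

Step 8
Reactants: 11 1,2,3-tribromo-4-(2,4-dibromophenoxy)-5-methoxybenzene
Product: 12 3,4,5-tribromo-2-(2,4-dibromophenoxy)phenol
Conditions: BBr3, CH2Cl2, −78 °C to rt; H2O
Reagents that add atoms: none
Why: Lewis-acid cleavage of the aryl methyl ether by BBr3 (bromide attacks the O-methyl group of the boron-complexed ether) leaves diaryl ether and aryl bromide bonds untouched, as is routine for methoxylated polybrominated diphenyl ethers.

Step 9
Reactants: 12 3,4,5-tribromo-2-(2,4-dibromophenoxy)phenol; 13 3,5-dibromo-2-fluorobenzaldehyde
Product: 14 3,5-dibromo-2-[3,4,5-tribromo-2-(2,4-dibromophenoxy)phenoxy]benzaldehyde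
Conditions: K2CO3, DMAc, 100 °C
Reagents that add atoms: none
Why: SNAr: the fluoride ortho to the formyl group is displaced through a Meisenheimer adduct by a phenoxide that has only one ortho substituent, the bromines meta to the aldehyde are not activated, and the temperature is held at 100 °C so that no ortho bromine is displaced intramolecularly.

Step 10
Reactants: 14 3,5-dibromo-2-[3,4,5-tribromo-2-(2,4-dibromophenoxy)phenoxy]benzaldehyde
Product: 16 3,5-dibromo-2-[3,4,5-tribromo-2-(2,4-dibromophenoxy)phenoxy]phenol, via aryl formate 15 (not isolated)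
Conditions: mCPBA (1.2 equiv), CH2Cl2, 40 °C; then MeOH, HCl (cat.), rt
Reagents that add atoms: meta-chloroperoxybenzoic acid, O=C(OO)c1cccc(Cl)c1
Why: Baeyer-Villiger oxidation in which the aryl group, helped by its ortho aryloxy donor, migrates to oxygen in the Criegee intermediate to give the aryl formate, which mild methanolysis cleaves; this is the standard fluorobenzaldehyde route to ortho-hydroxylated polybrominated diphenyl ethers.

Step 11
Reactants: 16 3,5-dibromo-2-[3,4,5-tribromo-2-(2,4-dibromophenoxy)phenoxy]phenol
Product: 17 3,5-dibromo-2-[3,4,5-tribromo-2-(2,4-dibromophenoxy)phenoxy]phenyl hydrogen sulfate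
Conditions: SO3·pyridine (4 equiv), pyridine, rt to 40 °C; then Dowex 50W (H+ form), MeOH/H2O, 0 °C
Reagents that add atoms: sulfur trioxide pyridine complex, O=S(=O)([O-])[n+]1ccccc1
Why: O-Sulfonation of a phenol by the SO3·pyridine complex is the standard preparation of aryl sulfate monoesters, and brief cold cation exchange replaces pyridinium by a proton to give the hydrogen sulfate as drawn.

**Compound list**

1 | coumalic acid (2-oxo-2H-pyran-5-carboxylic acid) | O=C(O)c1ccc(=O)oc1 | starting material
2 | 3,5-dibromo-2H-pyran-2-one | O=c1occ(Br)cc1Br | intermediate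
3 | guaiacol (2-methoxyphenol) | COc1ccccc1O | starting material
4 | 2,3,4-tribromo-6-methoxyphenol (4,5,6-tribromoguaiacol) | COc1cc(Br)c(Br)c(Br)c1O | intermediate
5 | 1,2,3-tribromo-4-(2-bromoethoxy)-5-methoxybenzene | COc1cc(Br)c(Br)c(Br)c1OCCBr | intermediate
6 | 1,2,3-tribromo-4-(ethenyloxy)-5-methoxybenzene | COc1cc(Br)c(Br)c(Br)c1OC=C | intermediate
7 | 1,2,3-tribromo-4-(1,2-dibromoethoxy)-5-methoxybenzene, racemic, not isolated | COc1cc(Br)c(Br)c(Br)c1OC(Br)CBr | intermediate
8 | 1,2,3-tribromo-4-{[(Z)-2-bromoethenyl]oxy}-5-methoxybenzene (Z isomer drawn; a minor E isomer would be carried on) | COc1cc(Br)c(Br)c(Br)c1O/C=C\Br | intermediate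
9 | 1,2,3-tribromo-4-(ethynyloxy)-5-methoxybenzene | COc1cc(Br)c(Br)c(Br)c1OC#C | intermediate
10 | 4,6-dibromo-8-(2,3,4-tribromo-6-methoxyphenoxy)-2-oxabicyclo[2.2.2]octa-5,7-dien-3-one, racemic, not isolated | COc1cc(Br)c(Br)c(Br)c1OC1=CC2OC(=O)C1(Br)C=C2Br | intermediate
11 | 1,2,3-tribromo-4-(2,4-dibromophenoxy)-5-methoxybenzene | COc1cc(Br)c(Br)c(Br)c1Oc1ccc(Br)cc1Br | intermediate
12 | 3,4,5-tribromo-2-(2,4-dibromophenoxy)phenol | Oc1cc(Br)c(Br)c(Br)c1Oc1ccc(Br)cc1Br | intermediate
13 | 3,5-dibromo-2-fluorobenzaldehyde | O=Cc1cc(Br)cc(Br)c1F | starting material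
14 | 3,5-dibromo-2-[3,4,5-tribromo-2-(2,4-dibromophenoxy)phenoxy]benzaldehyde | O=Cc1cc(Br)cc(Br)c1Oc1cc(Br)c(Br)c(Br)c1Oc1ccc(Br)cc1Br | intermediate
15 | 3,5-dibromo-2-[3,4,5-tribromo-2-(2,4-dibromophenoxy)phenoxy]phenyl formate, not isolated | O=COc1cc(Br)cc(Br)c1Oc1cc(Br)c(Br)c(Br)c1Oc1ccc(Br)cc1Br | intermediate
16 | 3,5-dibromo-2-[3,4,5-tribromo-2-(2,4-dibromophenoxy)phenoxy]phenol | Oc1cc(Br)cc(Br)c1Oc1cc(Br)c(Br)c(Br)c1Oc1ccc(Br)cc1Br | intermediate
17 | bromoiesol A sulfate, 3,5-dibromo-2-[3,4,5-tribromo-2-(2,4-dibromophenoxy)phenoxy]phenyl hydrogen sulfate | O=S(=O)(O)Oc1cc(Br)cc(Br)c1Oc1cc(Br)c(Br)c(Br)c1Oc1ccc(Br)cc1Br | target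

**Step count**

Total step count: 11.
Longest linear sequence: 10 steps (guaiacol 3 to target 17, steps 2 to 11); the pyrone branch adds 1 step.

**Steps most likely to fail**

Step 7 (cycloaddition). The cycloaddition of the only moderately electron-poor pyrone may be slower than self-oligomerisation or adventitious hydration of the terminal ynol ether, and the orientation may be less than complete, so that the 3,5-dibromophenyl isomer contaminates the ether. The fallback sets out from phenol 4 and puts ring C on the hindered oxygen as a preformed aryl cation equivalent. 1,3-Dibromobenzene would be converted with (IO)2SO4 in H2SO4, then NaCl, into bis(2,4-dibromophenyl)iodonium chloride F1. The sodium phenoxide of 4 (NaOH, H2O/dioxane, 90 °C) would then be arylated by ligand coupling at iodine, a reaction that tolerates two ortho substituents on the phenoxide. This gives 11 directly, and the route is rejoined there.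

Step 6 (second dehydrobromination). The elimination may stall for the E isomer, tert-butoxide may add across the new triple bond, or the terminal ynol ether may polymerise on concentration. The fallback sets out from phenol 4 and builds ring C by substitution chemistry. SNAr with 2-bromo-1-fluoro-4-nitrobenzene (K2CO3, DMF, 60 °C) should give 1,2,3-tribromo-4-(2-bromo-4-nitrophenoxy)-5-methoxybenzene F2. Reduction with Fe powder and NH4Cl in EtOH/H2O should give 3-bromo-4-(2,3,4-tribromo-6-methoxyphenoxy)aniline F3. Diazotisation (NaNO2, aq HBr/MeCN, 0 °C) would give 3-bromo-4-(2,3,4-tribromo-6-methoxyphenoxy)benzenediazonium bromide F4, and Sandmeyer bromination with CuBr would deliver 11, where the route is rejoined.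

Step 10 (Baeyer-Villiger oxidation). In the Criegee intermediate of the dibromo-substituted, electron-poor aldehyde, hydrogen may migrate instead of the aryl group, so that the aldehyde is merely oxidised to the carboxylic acid. The fallback sets out from aldehyde 14 and changes the competing migrating group from hydrogen to methyl. Addition of MeMgBr (THF, −78 °C) should give racemic 1-{3,5-dibromo-2-[3,4,5-tribromo-2-(2,4-dibromophenoxy)phenoxy]phenyl}ethan-1-ol F5. Oxidation with Dess-Martin periodinane should give 1-{3,5-dibromo-2-[3,4,5-tribromo-2-(2,4-dibromophenoxy)phenoxy]phenyl}ethan-1-one F6. Baeyer-Villiger oxidation with CF3CO3H (from (CF3CO)2O and urea·H2O2, Na2HPO4, CH2Cl2), in which aryl migrates in preference to methyl, should give 3,5-dibromo-2-[3,4,5-tribromo-2-(2,4-dibromophenoxy)phenoxy]phenyl acetate F7. Methanolysis (K2CO3, MeOH, 0 °C) returns to phenol 16.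

**Further compounds**

F1 | step 7 | bis(2,4-dibromophenyl)iodonium chloride | Brc1ccc([I+]c2ccc(Br)cc2Br)c(Br)c1.[Cl-]
F2 | step 6 | 1,2,3-tribromo-4-(2-bromo-4-nitrophenoxy)-5-methoxybenzene | COc1cc(Br)c(Br)c(Br)c1Oc1ccc([N+](=O)[O-])cc1Br
F3 | step 6 | 3-bromo-4-(2,3,4-tribromo-6-methoxyphenoxy)aniline | COc1cc(Br)c(Br)c(Br)c1Oc1ccc(N)cc1Br
F4 | step 6 | 3-bromo-4-(2,3,4-tribromo-6-methoxyphenoxy)benzenediazonium bromide | COc1cc(Br)c(Br)c(Br)c1Oc1ccc([N+]#N)cc1Br.[Br-]
F5 | step 10 | 1-{3,5-dibromo-2-[3,4,5-tribromo-2-(2,4-dibromophenoxy)phenoxy]phenyl}ethan-1-ol, racemic | CC(O)c1cc(Br)cc(Br)c1Oc1cc(Br)c(Br)c(Br)c1Oc1ccc(Br)cc1Br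
F6 | step 10 | 1-{3,5-dibromo-2-[3,4,5-tribromo-2-(2,4-dibromophenoxy)phenoxy]phenyl}ethan-1-one | CC(=O)c1cc(Br)cc(Br)c1Oc1cc(Br)c(Br)c(Br)c1Oc1ccc(Br)cc1Br
F7 | step 10 | 3,5-dibromo-2-[3,4,5-tribromo-2-(2,4-dibromophenoxy)phenoxy]phenyl acetate | CC(=O)Oc1cc(Br)cc(Br)c1Oc1cc(Br)c(Br)c(Br)c1Oc1ccc(Br)cc1Br
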